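At early times the south-west run, a closed isothermal flask, consumes starting material quickly and then stalls, and the height of that stall is the first thing to watch.

| flask | starting material | coupling partner | protic impurity | remark | time |
|---|---|---|---|---|---|
| south-west | 1 M | 0.60 M | 0.10 M | run made earlier |  |
| flask | 0.50 M | 0.600 M | 0.100 M |  | 15 d |

south-west run (percent of the starting material charged)

| time / d | isomer of the product / % | target / % | starting material / % |
|---|---|---|---|
| 0.417 | 0 | 33.1 | 37.4 |
| 1.04 | 1.0 | 45.4 | 34.2 |
| 2.08 | 1.5 | 45.2 | 33.9 |
| 3.00 | 2.1 | 44.5 | 33.1 |

(each reading ± 0.5 percentage points)

- share of isomer of the product in isomer of the product plus target at 80 min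
- share of isomer of the product in isomer of the product plus target at 15 d



South-west starting material reads 34.2% at 1.04 d and 33.1% at 3.00 d, near the 30.0% expected if each coupling partner and each protic impurity takes one starting material. The crossing therefore lies where charged [starting material] equals charged [coupling partner] plus charged [protic impurity]. The flask lies below it, with more coupling partner and protic impurity charged than starting material, and the surplus is 0.200 M: charged [coupling partner] plus charged [protic impurity] minus charged [starting material].

South-west has 20.3% of its charge unaccounted for, more than the 10.0% its protic impurity can quench, so the reckoning here lets the surplus consume target. Target plus isomer in the flask then end near 40.0% of the charge. If isomer grows in proportion to that pool, pool size cancels from the share, and the south-west shares, 2.16% at 1.04 d and 4.51% at 3.00 d, carry over. Their slope of 0.0120 d⁻¹ gives 18.9% at 15 d.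

The weak link is the start. A line through zero is not assured, since this one gives 0.974% at 80 min, and a scatter of 0.5 percentage points cannot exclude that.

The forecast gives 0.1% and 18%, on the ground that “the isomer appears to form from the target”. Its early share is lower than this reckoning's.

The flask gives 1.43% and 13.5%, and the forecast stands within its margins.

    intermediate ⇌ isomer of the product (K = 4.02, k = 4.45 × 10⁻⁵ min⁻¹)
    starting material + protic impurity → quenched substrate (k = 0.0306 M⁻¹ min⁻¹)
    coupling partner + target → over-reaction product (k = 0.00210 M⁻¹ min⁻¹)
    intermediate ⇌ target (K = 7.16, k = 0.00321 min⁻¹)
    starting material + coupling partner → intermediate + by-product (k = 0.00754 M⁻¹ min⁻¹)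

At 0.114 d the flask spends coupling partner on starting material at 16 times its rate on target, while target's half-life by that second step is 0.58 d, shorter than 15 d. The surplus amounts to 40.0% of the charge, and at 15.0 d the flask holds 40.6% over-reaction product, more than its 30.0% target. With 2.0 M of starting material the surplus is −1.30 M, which leaves 65.0% of that charge unconsumed, and that flask holds 65.4% starting material at 15.0 d.

Readings and results stem from a simulated flask on assumed constants.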